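**Retrosynthetic overview**
1. Hernanol (3R,4R) ⇐ doubly O-benzylated α-carboxy lactone 10. One telescoped hydrogenolysis / decarboxylation / epimerisation removes every auxiliary atom and sets C3 trans to C4 under thermodynamic control.
2. 10 ⇐ cyclopropane-fused lactone 5 + aryl Grignard (from 6) + benzylic bromide 7. Cu-catalysed homoconjugate opening makes the Ar–CH2 bond, and the enolate is benzylated in the same flask.
3. 5 ⇐ dibenzyl malonate 1 + (R)-epichlorohydrin 2. The cyclopropane and the γ-lactone close in one operation, and C5 of 5 becomes C4 of the target.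
4. Ring order: cyclopropane, then γ-lactone (both in step 1). The cyclopropane is cleaved in step 2, the lactone is carried to the end, and both arenes are bought.

Assumption: aryl bromide 6 and benzylic bromide 7 are bought as catalogue compounds.

**Step 1**
Reactants: 1 dibenzyl malonate; 2 (R)-epichlorohydrin
Product: 5 benzyl (1R,5R)-2-oxo-3-oxabicyclo[3.1.0]hexane-1-carboxylate, via epoxy-malonate 3 (not isolated), via cyclopropylcarbinol 4 (not isolated)
Conditions: t-BuOK (1.05 equiv), 1 (1.2 equiv), t-BuOH/THF, 0 °C; add 2 (1.0 equiv), rt, then 65 °C, 16 h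
Reagents that add atoms: none
Why: Malonate double-alkylation/lactonisation cascade (the dialkyl malonate–epichlorohydrin annulation, here with the dibenzyl ester): the malonate opens the epoxide of 2 at CH2, the alkoxide closes onto CH2Cl to give epoxide 3, a second deprotonation triggers 3-exo-tet opening with inversion to cyclopropane alkoxide 4, and this lactonises onto the cis ester, so both rings form in one flask and C5 is set from (R)-2 by a single clean inversion.

**Step 2**
Reactants: 5 benzyl (1R,5R)-2-oxo-3-oxabicyclo[3.1.0]hexane-1-carboxylate; 6 1-(benzyloxy)-4-bromo-2-methoxybenzene; 7 3,4,5-trimethoxybenzyl bromide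
Product: 10 benzyl (3S,4R)-4-[4-(benzyloxy)-3-methoxybenzyl]-2-oxo-3-(3,4,5-trimethoxybenzyl)tetrahydrofuran-3-carboxylate, via aryl Grignard 8 (not isolated), via magnesium enolate 9 (not isolated)
Conditions: 6 (1.3 equiv), Mg, THF, 50 °C; add to 5, CuI (15 mol %), THF, −40 → −10 °C; then 7 (1.6 equiv), DMPU, 0 °C → rt
Reagents that add atoms: none
Why: Cu-catalysed homoconjugate (SN2-type) addition of Grignard 8 to the doubly activated cyclopropane occurs at the unsubstituted C6 and leaves C5 untouched, and the chelated enolate 9 is then C-benzylated by the reactive bromide 7 anti to the C4 substituent (tandem conjugate addition–enolate alkylation); the configuration of the quaternary C3 is unimportant because step 3 erases it.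

**Step 3**
Reactants: 10 benzyl (3S,4R)-4-[4-(benzyloxy)-3-methoxybenzyl]-2-oxo-3-(3,4,5-trimethoxybenzyl)tetrahydrofuran-3-carboxylate
Product: 13 hernanol [(3R,4R)-4-(4-hydroxy-3-methoxybenzyl)-3-(3,4,5-trimethoxybenzyl)dihydrofuran-2(3H)-one], via half-acid 11 (not isolated), via cis epimer 12 (not isolated)
Conditions: H2 (1 atm), 10% Pd/C, EtOAc/EtOH, rt; filter; PhMe, 110 °C; then DBU (0.5 equiv), 110 °C; 1 M HCl work-up
Reagents that add atoms: none
Why: Hydrogenolysis cleaves the benzyl ester and the aryl benzyl ether, the resulting malonic half-acid 11 decarboxylates thermally through its enol, and DBU equilibrates the kinetically favoured cis epimer 12 to the more stable trans lactone, which fixes C3 as R relative to the non-epimerisable C4 (R).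

**Compound list**
1 | dibenzyl malonate | O=C(CC(=O)OCc1ccccc1)OCc1ccccc1 | starting material
2 | (R)-epichlorohydrin | ClC[C@H]1CO1 | starting material
3 | dibenzyl 2-{[(2R)-oxiran-2-yl]methyl}malonate | O=C(OCc1ccccc1)C(C[C@@H]1CO1)C(=O)OCc1ccccc1 | intermediate (not isolated)
4 | dibenzyl (2R)-2-(hydroxymethyl)cyclopropane-1,1-dicarboxylate (present as its potassium alkoxide) | OC[C@@H]1CC1(C(=O)OCc1ccccc1)C(=O)OCc1ccccc1 | intermediate (not isolated)
5 | benzyl (1R,5R)-2-oxo-3-oxabicyclo[3.1.0]hexane-1-carboxylate | O=C1OC[C@@H]2C[C@]12C(=O)OCc1ccccc1 | intermediate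
6 | 1-(benzyloxy)-4-bromo-2-methoxybenzene | COc1cc(Br)ccc1OCc1ccccc1 | starting material
7 | 3,4,5-trimethoxybenzyl bromide | COc1cc(CBr)cc(OC)c1OC | starting material
8 | [4-(benzyloxy)-3-methoxyphenyl]magnesium bromide | COc1cc([Mg]Br)ccc1OCc1ccccc1 | intermediate (not isolated)
9 | bromomagnesium enolate of benzyl (4R)-4-[4-(benzyloxy)-3-methoxybenzyl]-2-oxotetrahydrofuran-3-carboxylate | Br[Mg]OC(OCc1ccccc1)=C1C(=O)OC[C@@H]1Cc1ccc(OCc2ccccc2)c(OC)c1 | intermediate (not isolated)
10 | benzyl (3S,4R)-4-[4-(benzyloxy)-3-methoxybenzyl]-2-oxo-3-(3,4,5-trimethoxybenzyl)tetrahydrofuran-3-carboxylate | O=C1OC[C@H](Cc2ccc(OCc3ccccc3)c(OC)c2)[C@]1(Cc1cc(OC)c(OC)c(OC)c1)C(=O)OCc1ccccc1 | intermediate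
11 | (3R,4R)-4-(4-hydroxy-3-methoxybenzyl)-2-oxo-3-(3,4,5-trimethoxybenzyl)tetrahydrofuran-3-carboxylic acid | O=C1OC[C@H](Cc2ccc(O)c(OC)c2)[C@]1(Cc1cc(OC)c(OC)c(OC)c1)C(=O)O | intermediate (not isolated)
12 | (3S,4R)-4-(4-hydroxy-3-methoxybenzyl)-3-(3,4,5-trimethoxybenzyl)dihydrofuran-2(3H)-one (cis epimer) | COc1cc(C[C@H]2COC(=O)[C@H]2Cc2cc(OC)c(OC)c(OC)c2)ccc1O | intermediate (not isolated)
13 | hernanol, (3R,4R)-4-(4-hydroxy-3-methoxybenzyl)-3-(3,4,5-trimethoxybenzyl)dihydrofuran-2(3H)-one | COc1cc(C[C@H]2COC(=O)[C@@H]2Cc2cc(OC)c(OC)c(OC)c2)ccc1O | target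

**Totals**
Total step count: 3. Longest linear sequence: 3 (steps 1 → 2 → 3).

**Steps most likely to fail, with fallbacks**

Step 2 (highest risk). The chelated magnesium enolate 9 may react too slowly with 7, and residual Grignard/copper can consume 7 by cross-coupling. The fallback gives up the tandem. Setting out from 5, only the Cu-catalysed addition of 8 is run and the mixture is quenched with aqueous NH4Cl. This gives isolable benzyl (4R)-4-[4-(benzyloxy)-3-methoxybenzyl]-2-oxotetrahydrofuran-3-carboxylate F1, whose C3 epimer mixture is irrelevant. This malonate-type C–H acid is then C-benzylated with 7 as its potassium enolate (K2CO3, acetone, reflux) in a separate operation, which returns to the route at 10.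

Step 1. With the dibenzyl ester, direct chloride displacement can compete with epoxide opening and erode the ee, and alkoxide exchange can lower the yield. The fallback builds the same bicycle by metal-carbene chemistry, still closing both rings at once. Setting out from 1, half-saponification (KOH, 1 equiv, BnOH/THF, then acid) gives benzyl hydrogen malonate F2. Esterification with allyl alcohol (EDC, DMAP, CH2Cl2) gives allyl benzyl malonate F3. Diazo transfer (p-ABSA, Et3N, MeCN) gives allyl benzyl 2-diazomalonate F4. Enantioselective intramolecular cyclopropanation with a chiral Co(II) amidoporphyrin (or Ru(II)–Pheox) catalyst, antipode chosen for the (1R,5R) series, returns to the route at 5. The ee of this step would have to be checked and, if needed, upgraded by recrystallisation.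

Step 3. Decarboxylation may be incomplete, or the cis/trans equilibration may be unsatisfactory in the presence of the free phenol. The fallback separates the two events and changes the decarboxylation mechanism. Setting out from 10, Krapcho dealkoxycarbonylation (LiCl, wet DMSO, 150 °C) removes the benzyl ester by chloride attack under conditions that equilibrate C3. This gives (3R,4R)-4-[4-(benzyloxy)-3-methoxybenzyl]-3-(3,4,5-trimethoxybenzyl)dihydrofuran-2(3H)-one F5, which is purified as the trans lactone. Hydrogenolysis of the aryl benzyl ether (H2, Pd/C, EtOAc) then returns to the route at 13.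

**Further compounds**
F1 | step 2 | benzyl (4R)-4-[4-(benzyloxy)-3-methoxybenzyl]-2-oxotetrahydrofuran-3-carboxylate | O=C1OC[C@H](Cc2ccc(OCc3ccccc3)c(OC)c2)C1C(=O)OCc1ccccc1
F2 | step 1 | benzyl hydrogen malonate | O=C(O)CC(=O)OCc1ccccc1
F3 | step 1 | allyl benzyl malonate | C=CCOC(=O)CC(=O)OCc1ccccc1
F4 | step 1 | allyl benzyl 2-diazomalonate | C=CCOC(=O)C(=[N+]=[N-])C(=O)OCc1ccccc1
F5 | step 3 | (3R,4R)-4-[4-(benzyloxy)-3-methoxybenzyl]-3-(3,4,5-trimethoxybenzyl)dihydrofuran-2(3H)-one | COc1cc(C[C@H]2COC(=O)[C@@H]2Cc2cc(OC)c(OC)c(OC)c2)ccc1OCc1ccccc1
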